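**Retrosynthetic overview**

Numbering: decalin C1–C10 (C4 gem-dimethyl, C5=C6, C8–CH3, quaternary C9, C10–H), benzylic C11, arene C1'–C6'. The plan rests on the arene: C1' (bearing C11) is ortho to C6' (the sulfated oxygen) and C6'–O is para to C3'–O, the 2-alkyl-4-alkoxyphenol array that a terminal alkyne, an alkenyl(alkoxy)carbene and CO assemble with only C6'–OH free.
Arene ⇒ C9-propargyl decalin 26 + chromium carbene 33 (bonds C2'–C3', C1'–C6', C5'–C6'); afterwards C5' formylation, C6' trichloroethyl sulfate, BCl3, Zn.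
Alkyne 26 ⇒ ring B enone 15 by annulation of ring A: cuprate addition at C10 (C10–C1), aldol condensation (C4–C5), Me2CuLi at C4 with enolate triflation, Pd/formate reduction (C5=C6).
Enone 15 ⇒ (R)-5-methylcyclohex-2-enone (from (R)-pulegone, which supplies C8) by α′-propargylation then α′-methylation (C9) and a Wharton 1,3-carbonyl transposition.
Ring order: ring B (chiral pool), then ring A (annulation), then the benzene ring (benzannulation).

Key step: step 16

Assumption: the target is drawn as the free aryl hydrogen sulfate; the sulfate is released as its ammonium salt and brought to the acid form by cold cation exchange just before use.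

**Route**

Step 1
Reactants: 1 (R)-pulegone
Product: 2 pulegone oxide (6R)-2,2,6-trimethyl-1-oxaspiro[2.5]octan-4-one (both spiro epimers)
Conditions: 30% H2O2, LiOH, MeOH, 0 °C to rt
Reagents that add atoms: hydrogen peroxide, OO
Why: Weitz–Scheffer nucleophilic epoxidation of the electron-poor enone, in which both epoxide epimers serve because the spiro carbon is flattened again in step 3 and the methyl-bearing stereocentre (future C8) is not touched.

Step 2
Reactants: 2 pulegone oxide
Product: 4 (5R)-5-methyl-2-(phenylsulfanyl)cyclohexan-1-one (C2 epimers), via ring-opened alkoxide 3 (not isolated)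
Conditions: PhSH, NaH, THF, reflux
Reagents that add atoms: thiophenol, Sc1ccccc1
Why: thiolate opening of the epoxide at the α-keto carbon followed by retro-aldol loss of acetone from the tertiary alkoxide is the established degradation of pulegone oxide and leaves C5 unchanged.

Step 3
Reactants: 4 (5R)-5-methyl-2-(phenylsulfanyl)cyclohexan-1-one
Product: 6 (R)-5-methylcyclohex-2-en-1-one, via sulfoxide 5 (not isolated)
Conditions: NaIO4, MeOH–H2O, 0 °C to rt; then CaCO3, toluene, 110 °C
Reagents that add atoms: none
Why: sulfide oxidation and thermal syn-elimination of the α-sulfinyl ketone (sulfoxide pyrolysis) can only eliminate towards C3 and so gives the conjugated enone with the C5 stereocentre intact.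

Step 4
Reactants: 6 (R)-5-methylcyclohex-2-en-1-one; 7 3-bromo-1-(triisopropylsilyl)prop-1-yne
Product: 9 (5R,6S)-5-methyl-6-[3-(triisopropylsilyl)prop-2-yn-1-yl]cyclohex-2-en-1-one (trans; any cis epimer is carried on), via lithium dienolate 8 (not isolated)
Conditions: LiN(iPr)2, THF, −78 °C; then 7, −78 to −20 °C
Reagents that add atoms: none
Why: kinetic α′-deprotonation gives the cross-conjugated dienolate, and its SN2 enolate alkylation by the silyl-capped propargylic bromide occurs at C6 mainly anti to the C5 methyl, a configuration that is erased again in step 5.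

Step 5
Reactants: 9 (5R,6S)-5-methyl-6-[3-(triisopropylsilyl)prop-2-yn-1-yl]cyclohex-2-en-1-one
Product: 11 (5R,6R)-5,6-dimethyl-6-[3-(triisopropylsilyl)prop-2-yn-1-yl]cyclohex-2-en-1-one, via lithium dienolate 10 (not isolated)
Conditions: LiN(iPr)2, THF, −78 to 0 °C; then MeI, DMPU, −78 to 0 °C
Reagents that add atoms: iodomethane, CI
Why: in this enolate alkylation the C5 methyl sits pseudoaxial to avoid allylic strain with the C6 substituent, so iodomethane enters anti to it and sets the quaternary centre (future C9) with its methyl trans to the C8 methyl, as known for sequential α′-alkylation of 5-substituted cyclohexenones.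

Step 6
Reactants: 11 (5R,6R)-5,6-dimethyl-6-[3-(triisopropylsilyl)prop-2-yn-1-yl]cyclohex-2-en-1-one
Product: 12 (5R,6R)-2,3-epoxy-5,6-dimethyl-6-[3-(triisopropylsilyl)prop-2-yn-1-yl]cyclohexan-1-one (epoxide oxygen expected trans to the C5 methyl)
Conditions: 30% H2O2, NaOH, MeOH, 0 °C
Reagents that add atoms: hydrogen peroxide, OO
Why: Weitz–Scheffer epoxidation of the enone, whose facial outcome is of no consequence because the oxygen-bearing β-carbon becomes a carbonyl carbon in step 8, while the triisopropylsilyl-capped alkyne tolerates the cold base.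

Step 7
Reactants: 12 epoxy ketone
Product: 14 (4R,5R)-4,5-dimethyl-4-[3-(triisopropylsilyl)prop-2-yn-1-yl]cyclohex-2-en-1-ol (hydroxyl trans to the C5 methyl), via epoxy hydrazone 13 (not isolated)
Conditions: N2H4·H2O, AcOH (cat.), MeOH, 0 °C to rt
Reagents that add atoms: none
Why: Wharton transposition, in which the epoxy hydrazone opens to an allylic diazene that loses dinitrogen, moves the oxygen to the future C6 and the alkene to C5=C10 next to the quaternary carbon.

Step 8
Reactants: 14 allylic alcohol
Product: 15 (4R,5R)-4,5-dimethyl-4-[3-(triisopropylsilyl)prop-2-yn-1-yl]cyclohex-2-en-1-one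
Conditions: Dess–Martin periodinane, NaHCO3, CH2Cl2, rt
Reagents that add atoms: none
Why: Dess–Martin oxidation of the secondary allylic alcohol completes the 1,3-carbonyl transposition and gives the ring B enone whose β-carbon is the future C10.

Step 9
Reactants: 15 ring B enone; 16 2-(3-chloropropyl)-2-methyl-1,3-dioxolane
Product: 19 keto ketal 3-[3-(2-methyl-1,3-dioxolan-2-yl)propyl]-4,5-dimethyl-4-[3-(triisopropylsilyl)prop-2-yn-1-yl]cyclohexan-1-one (side chain at C10 trans to the C8 methyl and cis to the C9 methyl), via Grignard reagent 17 (not isolated), via silyl enol ether 18 (not isolated)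
Conditions: 16, Mg (I2-activated), THF, 60 °C; then CuBr·SMe2 (15 mol%), Me3SiCl, 15, THF, −78 to −30 °C; then K2CO3, MeOH, 0 °C
Reagents that add atoms: none
Why: in this copper-catalysed, Me3SiCl-accelerated Grignard conjugate addition the nucleophile enters C10 trans to the C8 methyl (the rule for 5-substituted cyclohexenones) and anti to the pseudoaxial C9 propargyl group of the conformer with equatorial C8 methyl, so the new C10–C1 bond is cis to the C9 methyl as the target requires.

Step 10
Reactants: 19 keto ketal
Product: 22 bicyclic enone (ring A closed; C6 ketone conjugated with C5=C4, C4 bearing one methyl), via diketone 20 (not isolated), via aldol 21 (not isolated)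
Conditions: 2 M HCl, THF, 60 °C
Reagents that add atoms: none
Why: acetal hydrolysis and intramolecular aldol condensation (6-enolexo-exo-trig attack of the C5 enol on the side-chain ketone) close ring A at C4–C5 and dehydrate to the conjugated enone, while C10, being β to the ring ketone, cannot epimerise.

Step 11
Reactants: 22 bicyclic enone
Product: 24 enol triflate (C6–OTf, C5=C6, C4 gem-dimethyl), via lithium enolate 23 (not isolated)
Conditions: Me2CuLi (from MeLi and CuI), Et2O, −20 to 0 °C; then PhNTf2, THF, 0 °C to rt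
Reagents that add atoms: methyllithium (delivered as Me2CuLi), [Li]C; N-phenylbis(trifluoromethanesulfonimide), O=S(=O)(N(c1ccccc1)S(=O)(=O)C(F)(F)F)C(F)(F)F
Why: cuprate conjugate addition to the s-cis alkylidene ketone (the reactivity of pulegone itself) makes C4 the gem-dimethyl carbon without creating a stereocentre, and O-sulfonylation of the regiodefined enolate fixes the double bond at C5=C6.

Step 12
Reactants: 24 enol triflate
Product: 25 (8R,9R,10S)-decalin with C9–CH2–C≡C–Si(iPr)3, C5=C6 and C4 gem-dimethyl
Conditions: Pd(OAc)2 (5 mol%), PPh3, Bu3N, HCO2H, DMF, 60 °C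
Reagents that add atoms: none
Why: palladium-catalysed formate reduction of the enol triflate (oxidative addition, formate exchange, decarboxylation, C–H reductive elimination) replaces the triflate by hydrogen with the alkene held at C5=C6, and the bulky silyl-capped alkyne does not engage the hindered vinylpalladium.

Step 13
Reactants: 25 silyl alkyne
Product: 26 (8R,9R,10S)-9-(prop-2-yn-1-yl) decalin (terminal alkyne)
Conditions: Bu4NF, THF, 0 °C to rt
Reagents that add atoms: none
Why: fluoride-induced protodesilylation of the alkynylsilane frees the terminal alkyne, and nothing else in 25 responds to fluoride.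

Step 14
Reactants: 27 isopropyl vinyl ether; 28 Cr(CO)6
Product: 31 tetramethylammonium pentacarbonyl[(1-isopropoxyvinyl)(oxido)carbene]chromate, via 1-isopropoxyvinyllithium 29 (not isolated), via lithium acyl chromate 30 (not isolated)
Conditions: t-BuLi, THF–pentane, −78 to 0 °C; then Cr(CO)6, Et2O, 0 °C to rt; then Me4NBr, H2O
Reagents that add atoms: tetramethylammonium bromide, C[N+](C)(C)C.[Br-]
Why: α-lithiation of the vinyl ether and addition of the vinyllithium to a CO ligand (Fischer acyl metalate synthesis) give the acyl chromate, which cation metathesis turns into its storable tetramethylammonium salt.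

Step 15
Reactants: 31 tetramethylammonium acyl chromate
Product: 33 pentacarbonyl[isopropoxy(1-isopropoxyvinyl)carbene]chromium, via acetoxycarbene complex 32 (not isolated)
Conditions: AcBr, CH2Cl2, −40 °C; then i-PrOH, −40 to 0 °C
Reagents that add atoms: propan-2-ol, CC(C)O
Why: O-acylation of the acyl chromate and addition–elimination of isopropanol at the carbene carbon (the acyloxycarbene alcoholysis route to alkoxycarbene complexes) install the secondary alkoxy group that direct alkylation would deliver poorly.

Step 16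
Reactants: 26 terminal alkyne; 33 carbene complex
Product: 35 2-(decalinylmethyl)-4,5-diisopropoxyphenol (C6'–OH free; isopropyl ethers at C3' and C4'), via tricarbonylchromium arene complex 34 (not isolated)
Conditions: 33 (1.5 equiv), THF (degassed), 55 °C; then air, MeCN, rt; chromatography under argon
Reagents that add atoms: none
Why: Thermal CO loss from 33 lets alkyne 26 coordinate and insert into the Cr=C bond with its unsubstituted carbon joined to the carbene carbon (C2'–C3'), the resulting vinylcarbene inserts CO to a chromium-bound dienylketene (C1'–C6'), and ring closure onto the vinyl terminus (C5'–C6') followed by enolisation gives the phenol, first as its Cr(CO)3 complex. This is the Dötz benzannulation of an alkenyl(alkoxy)carbene chromium complex with a terminal alkyne. The single ring formed, the benzene ring, is closed by 6π-electrocyclisation of the dienylketene. No stereocentre is created, and C8, C9 and C10 lie outside the reacting system. The step needs regiocontrol, which the terminal alkyne secures because its bulky neopentyl-type CH2 substituent is placed next to the CO-derived carbon, and it needs phenol formation to outrun cyclobutenone and furan pathways, which an alkenyl complex in a coordinating ether at moderate temperature favours. Only the C6' hydroxyl is left free, the oxygen that must carry the sulfate.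

Step 17
Reactants: 35 phenol
Product: 36 C5'-formyl phenol (salicylaldehyde; CHO between C4'–OiPr and C6'–OH)
Conditions: MgCl2, Et3N, (CH2O)n, THF, reflux
Reagents that add atoms: paraformaldehyde (as formaldehyde), C=O
Why: magnesium phenoxide-directed ortho-formylation (Casnati–Skattebøl reaction) can only reach C5', the one free position ortho to the C6' hydroxyl, and a second formaldehyde oxidises the hydroxymethyl stage to the aldehyde.

Step 18
Reactants: 36 salicylaldehyde
Product: 37 aryl 2,2,2-trichloroethyl sulfate at C6'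
Conditions: Cl3CCH2OSO2Cl, Et3N, DMAP, THF, 0 °C to rt
Reagents that add atoms: 2,2,2-trichloroethyl chlorosulfate, ClS(=O)(=O)OCC(Cl)(Cl)Cl
Why: O-sulfonylation of the only free phenol with the chlorosulfate ester under nucleophilic catalysis gives a neutral sulfate diester, a protected sulfate expected to survive the Lewis acid of step 19.

Step 19
Reactants: 37 sulfate diester
Product: 39 C3',C4'-catechol still carrying the trichloroethyl sulfate, via cyclic chloroboronate 38 (not isolated)
Conditions: BCl3, CH2Cl2, −78 to −20 °C; then NaHCO3 (aq), 0 °C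
Reagents that add atoms: none
Why: Lewis-acid dealkylation of aryl isopropyl ethers by BCl3 (the C4' ether assisted by chelation to the ortho formyl group) is run cold and quenched into bicarbonate so that the C5=C6 alkene is not protonated and the electron-poor sulfate diester is left alone.

Step 20
Reactants: 39 catechol sulfate diester
Product: 41 target aryl hydrogen sulfate, via ammonium sulfate salt 40 (not isolated)
Conditions: Zn dust, HCO2NH4, MeOH, rt; then Dowex 50W (H+ form), MeOH–H2O, 0 °C
Reagents that add atoms: none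
Why: zinc-mediated reductive β-elimination of the trichloroethyl group (loss of 1,1-dichloroethene) unmasks the sulfate monoester under near-neutral conditions that spare aldehyde, catechol and alkene, and cold cation exchange gives the acid form.

**Compound list**

1 | (R)-pulegone | C[C@@H]1CCC(=C(C)C)C(=O)C1 | starting material
2 | pulegone oxide, (6R)-2,2,6-trimethyl-1-oxaspiro[2.5]octan-4-one (spiro epimers) | C[C@@H]1CCC2(OC2(C)C)C(=O)C1 | intermediate
3 | sodium 2-[(4R)-4-methyl-2-oxo-1-(phenylsulfanyl)cyclohexyl]propan-2-olate | C[C@@H]1CCC(Sc2ccccc2)(C(C)(C)[O-])C(=O)C1.[Na+] | intermediate (not isolated)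
4 | (5R)-5-methyl-2-(phenylsulfanyl)cyclohexan-1-one (C2 epimers) | C[C@@H]1CCC(Sc2ccccc2)C(=O)C1 | intermediate
5 | (5R)-5-methyl-2-(phenylsulfinyl)cyclohexan-1-one | C[C@@H]1CCC(S(=O)c2ccccc2)C(=O)C1 | intermediate (not isolated)
6 | (R)-5-methylcyclohex-2-en-1-one | C[C@@H]1CC=CC(=O)C1 | intermediate
7 | 3-bromo-1-(triisopropylsilyl)prop-1-yne | BrCC#C[Si](C(C)C)(C(C)C)C(C)C | starting material
8 | lithium cross-conjugated dienolate of 6 | C[C@@H]1CC=CC([O-])=C1.[Li+] | intermediate (not isolated)
9 | (5R,6S)-5-methyl-6-[3-(triisopropylsilyl)prop-2-yn-1-yl]cyclohex-2-en-1-one | C[C@@H]1CC=CC(=O)[C@H]1CC#C[Si](C(C)C)(C(C)C)C(C)C | intermediate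
10 | lithium cross-conjugated dienolate of 9 | C[C@@H]1CC=CC([O-])=C1CC#C[Si](C(C)C)(C(C)C)C(C)C.[Li+] | intermediate (not isolated)
11 | (5R,6R)-5,6-dimethyl-6-[3-(triisopropylsilyl)prop-2-yn-1-yl]cyclohex-2-en-1-one | C[C@@H]1CC=CC(=O)[C@]1(C)CC#C[Si](C(C)C)(C(C)C)C(C)C | intermediate
12 | (5R,6R)-2,3-epoxy-5,6-dimethyl-6-[3-(triisopropylsilyl)prop-2-yn-1-yl]cyclohexan-1-one (oxygen trans to C5 methyl) | C[C@@H]1C[C@H]2O[C@H]2C(=O)[C@]1(C)CC#C[Si](C(C)C)(C(C)C)C(C)C | intermediate
13 | hydrazone of epoxy ketone 12 | C[C@@H]1C[C@H]2O[C@H]2C(=NN)[C@]1(C)CC#C[Si](C(C)C)(C(C)C)C(C)C | intermediate (not isolated)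
14 | (4R,5R)-4,5-dimethyl-4-[3-(triisopropylsilyl)prop-2-yn-1-yl]cyclohex-2-en-1-ol (OH trans to C5 methyl) | C[C@@H]1C[C@@H](O)C=C[C@]1(C)CC#C[Si](C(C)C)(C(C)C)C(C)C | intermediate
15 | (4R,5R)-4,5-dimethyl-4-[3-(triisopropylsilyl)prop-2-yn-1-yl]cyclohex-2-en-1-one | C[C@@H]1CC(=O)C=C[C@]1(C)CC#C[Si](C(C)C)(C(C)C)C(C)C | intermediate
16 | 2-(3-chloropropyl)-2-methyl-1,3-dioxolane | CC1(CCCCl)OCCO1 | starting material
17 | [3-(2-methyl-1,3-dioxolan-2-yl)propyl]magnesium chloride | CC1(CCC[Mg]Cl)OCCO1 | intermediate (not isolated)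
18 | trimethylsilyl enol ether of 19 (C6–OSiMe3, C5=C6) | C[C@@H]1CC(O[Si](C)(C)C)=C[C@@H](CCCC2(C)OCCO2)[C@]1(C)CC#C[Si](C(C)C)(C(C)C)C(C)C | intermediate (not isolated)
19 | keto ketal: 4,5-dimethyl-3-[3-(2-methyl-1,3-dioxolan-2-yl)propyl]-4-[3-(triisopropylsilyl)prop-2-yn-1-yl]cyclohexan-1-one (C10 chain trans to C8 methyl) | C[C@@H]1CC(=O)C[C@@H](CCCC2(C)OCCO2)[C@]1(C)CC#C[Si](C(C)C)(C(C)C)C(C)C | intermediate
20 | diketone: 4,5-dimethyl-3-(4-oxopentyl)-4-[3-(triisopropylsilyl)prop-2-yn-1-yl]cyclohexan-1-one | C[C@@H]1CC(=O)C[C@@H](CCCC(C)=O)[C@]1(C)CC#C[Si](C(C)C)(C(C)C)C(C)C | intermediate (not isolated)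
21 | aldol: bicyclic β-hydroxy ketone (C4–OH, C4–CH3, C6 ketone; C4/C5 epimers) | C[C@@H]1CC(=O)C2[C@@H](CCCC2(C)O)[C@]1(C)CC#C[Si](C(C)C)(C(C)C)C(C)C | intermediate (not isolated)
22 | bicyclic enone (C6 ketone, C4=C5, C4–CH3, 8R,9R,10S) | C[C@@H]1CC(=O)C2=C(C)CCC[C@H]2[C@]1(C)CC#C[Si](C(C)C)(C(C)C)C(C)C | intermediate
23 | lithium enolate (C6–O, C5=C6, C4 gem-dimethyl) | C[C@@H]1CC([O-])=C2[C@@H](CCCC2(C)C)[C@]1(C)CC#C[Si](C(C)C)(C(C)C)C(C)C.[Li+] | intermediate (not isolated)
24 | enol triflate (C6–OTf, C5=C6) | C[C@@H]1CC(OS(=O)(=O)C(F)(F)F)=C2[C@@H](CCCC2(C)C)[C@]1(C)CC#C[Si](C(C)C)(C(C)C)C(C)C | intermediate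
25 | (8R,9R,10S)-decalin with C9–CH2–C≡C–Si(iPr)3 | C[C@@H]1CC=C2[C@@H](CCCC2(C)C)[C@]1(C)CC#C[Si](C(C)C)(C(C)C)C(C)C | intermediate
26 | (8R,9R,10S)-9-(prop-2-yn-1-yl)-4,4,8,9-tetramethyl-Δ5-decalin | C[C@@H]1CC=C2[C@@H](CCCC2(C)C)[C@]1(C)CC#C | intermediate
27 | isopropyl vinyl ether | C=COC(C)C | starting material
28 | hexacarbonylchromium, Cr(CO)6 | O=C=[Cr](=C=O)(=C=O)(=C=O)(=C=O)=C=O | starting material
29 | 1-isopropoxyvinyllithium | [Li]C(=C)OC(C)C | intermediate (not isolated)
30 | lithium pentacarbonyl[(1-isopropoxyvinyl)(oxido)carbene]chromate | C=C(OC(C)C)C([O-])=[Cr](=C=O)(=C=O)(=C=O)(=C=O)=C=O.[Li+] | intermediate (not isolated)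
31 | tetramethylammonium pentacarbonyl[(1-isopropoxyvinyl)(oxido)carbene]chromate | C=C(OC(C)C)C([O-])=[Cr](=C=O)(=C=O)(=C=O)(=C=O)=C=O.C[N+](C)(C)C | intermediate
32 | pentacarbonyl[acetoxy(1-isopropoxyvinyl)carbene]chromium | C=C(OC(C)C)C(OC(C)=O)=[Cr](=C=O)(=C=O)(=C=O)(=C=O)=C=O | intermediate (not isolated)
33 | pentacarbonyl[isopropoxy(1-isopropoxyvinyl)carbene]chromium | CC(C)OC(C(=C)OC(C)C)=[Cr](=C=O)(=C=O)(=C=O)(=C=O)=C=O | intermediate
34 | tricarbonyl(η6-arene)chromium complex of phenol 35 (drawn as two parts) | C[C@@H]1CC=C2[C@@H](CCCC2(C)C)[C@]1(C)Cc1cc(OC(C)C)c(OC(C)C)cc1O.O=C=[Cr](=C=O)=C=O | intermediate (not isolated)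
35 | phenol: C6'–OH free, isopropyl ethers at C3' and C4' | C[C@@H]1CC=C2[C@@H](CCCC2(C)C)[C@]1(C)Cc1cc(OC(C)C)c(OC(C)C)cc1O | intermediate
36 | C5'-formyl phenol | C[C@@H]1CC=C2[C@@H](CCCC2(C)C)[C@]1(C)Cc1cc(OC(C)C)c(OC(C)C)c(C=O)c1O | intermediate
37 | C6' aryl 2,2,2-trichloroethyl sulfate, diisopropyl ether | C[C@@H]1CC=C2[C@@H](CCCC2(C)C)[C@]1(C)Cc1cc(OC(C)C)c(OC(C)C)c(C=O)c1OS(=O)(=O)OCC(Cl)(Cl)Cl | intermediate
38 | cyclic chloroboronate of the C3',C4'-catechol | C[C@@H]1CC=C2[C@@H](CCCC2(C)C)[C@]1(C)Cc1cc2OB(Cl)Oc2c(C=O)c1OS(=O)(=O)OCC(Cl)(Cl)Cl | intermediate (not isolated)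
39 | C3',C4'-catechol with C6' trichloroethyl sulfate | C[C@@H]1CC=C2[C@@H](CCCC2(C)C)[C@]1(C)Cc1cc(O)c(O)c(C=O)c1OS(=O)(=O)OCC(Cl)(Cl)Cl | intermediate
40 | ammonium salt of the target sulfate | C[C@@H]1CC=C2[C@@H](CCCC2(C)C)[C@]1(C)Cc1cc(O)c(O)c(C=O)c1OS(=O)(=O)[O-].[NH4+] | intermediate (not isolated)
41 | CNP0115595.2 (8R,9R,10S) | C[C@@H]1CC=C2[C@@H](CCCC2(C)C)[C@]1(C)Cc1cc(O)c(O)c(C=O)c1OS(=O)(=O)O | target

**Step count**

Total steps: 20. Longest linear sequence: 18 (steps 1–13 and 16–20); the carbene branch is 2 steps (14 and 15).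

**Steps most likely to fail**

Step 16 (benzannulation). The α-alkoxyvinyl carbene may decompose thermally before the alkyne inserts. The vinylketene intermediate may collapse to cyclobutenone or furan products instead of electrocyclising. The electron-rich phenol may oxidise while the chromium is removed. Fallback, a Moore–Liebeskind cyclobutenone ring expansion, sets out from alkyne 26. Hydrozirconation with Cp2Zr(H)Cl and iodination give the (E)-vinyl iodide F1. Iodine–lithium exchange (t-BuLi, Et2O, −78 °C) and addition of the vinyllithium to 3-isopropoxycyclobut-3-ene-1,2-dione F2 follow. F2 is two known steps from commercial diisopropyl squarate, and the addition occurs at the carbonyl that is not deactivated as a vinylogous ester. Trapping the alkoxide with MOMCl gives the 4-alkenyl-4-(methoxymethoxy)cyclobutenone F3. Heating in toluene at 110 °C opens the four-membered ring to a dienylketene that closes and enolises to the phenol F4. F4 has the array of 35 with a methoxymethyl ether in place of the C3' isopropyl ether. Formylation as in step 17 gives the aldehyde F5, and sulfation as in step 18 gives the sulfate diester F6. BCl3 as in step 19 removes the isopropyl and methoxymethyl groups together, and the route is rejoined at 39.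

Step 19 (ether cleavage). The Lewis acid may cleave the S–O bonds of the sulfate diester, the unchelated C3' ether may be removed only partly, or the C5=C6 double bond may migrate under acid during the quench. Fallback reverses the order of unveiling and sulfation and sets out from 36. BCl3 at −78 °C on this sulfate-free substrate gives the triol aldehyde F7, handled under argon. One equivalent of 1,1'-carbonyldiimidazole in THF ties the catechol as the cyclic carbonate F8 and leaves the C6' hydroxyl free. SO3·pyridine in pyridine gives the pyridinium aryl sulfate F9. Cold aqueous NH3 in MeOH removes the carbonate, to which the sulfate salt is stable, and the route is rejoined at ammonium salt 40 without the trichloroethyl group or the zinc step.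

Step 7 (Wharton transposition). Hydrazone formation at the carbonyl flanked by the quaternary carbon may be slow, so that hydrazine opens the epoxide first. Fallback is a radical epoxide fragmentation and sets out from epoxy ketone 12. NaBH4 in MeOH gives the epoxy alcohol F10 (either carbinol epimer). 1,1'-Thiocarbonyldiimidazole gives the thiocarbonylimidazolide F11. Bu3SnH and AIBN in toluene at 80 °C generate the radical next to the epoxide, which opens to the allyloxy radical and takes hydrogen from the stannane. This is a Barton-type deoxygenation with oxirane opening, and it rejoins the route at allylic alcohol 14 with the same carbinol configuration.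

**Further compounds**

F1 | step 16 | (E)-vinyl iodide from hydrozirconation–iodination of 26 | C[C@@H]1CC=C2[C@@H](CCCC2(C)C)[C@]1(C)C/C=C/I
F2 | step 16 | 3-isopropoxycyclobut-3-ene-1,2-dione | CC(C)OC1=CC(=O)C1=O
F3 | step 16 | 4-alkenyl-3-isopropoxy-4-(methoxymethoxy)cyclobut-2-en-1-one (carbinol epimers) | C[C@@H]1CC=C2[C@@H](CCCC2(C)C)[C@]1(C)C/C=C/C1(OCOC)C(=O)C=C1OC(C)C
F4 | step 16 | phenol with C6'–OH free, C4' isopropyl ether and C3' methoxymethyl ether | C[C@@H]1CC=C2[C@@H](CCCC2(C)C)[C@]1(C)Cc1cc(OCOC)c(OC(C)C)cc1O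
F5 | step 16 | C5'-formyl derivative of F4 | C[C@@H]1CC=C2[C@@H](CCCC2(C)C)[C@]1(C)Cc1cc(OCOC)c(OC(C)C)c(C=O)c1O
F6 | step 16 | C6' 2,2,2-trichloroethyl sulfate of F5 | C[C@@H]1CC=C2[C@@H](CCCC2(C)C)[C@]1(C)Cc1cc(OCOC)c(OC(C)C)c(C=O)c1OS(=O)(=O)OCC(Cl)(Cl)Cl
F7 | step 19 | triol aldehyde (C3', C4', C6' hydroxyls free) | C[C@@H]1CC=C2[C@@H](CCCC2(C)C)[C@]1(C)Cc1cc(O)c(O)c(C=O)c1O
F8 | step 19 | cyclic carbonate of the C3',C4'-catechol with C6'–OH free | C[C@@H]1CC=C2[C@@H](CCCC2(C)C)[C@]1(C)Cc1cc2OC(=O)Oc2c(C=O)c1O
F9 | step 19 | pyridinium C6' aryl sulfate of the cyclic carbonate | C[C@@H]1CC=C2[C@@H](CCCC2(C)C)[C@]1(C)Cc1cc2OC(=O)Oc2c(C=O)c1OS(=O)(=O)[O-].c1cc[nH+]cc1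
F10 | step 7 | epoxy alcohol from reduction of 12 (carbinol epimers) | C[C@@H]1C[C@H]2O[C@H]2C(O)[C@]1(C)CC#C[Si](C(C)C)(C(C)C)C(C)C
F11 | step 7 | O-thiocarbonylimidazolide of F10 | C[C@@H]1C[C@H]2O[C@H]2C(OC(=S)n2ccnc2)[C@]1(C)CC#C[Si](C(C)C)(C(C)C)C(C)C
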